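Cyclopentene ring D (indene locants) is disconnected at both bonds to ring C: C7a–C1, between the vicinal quaternary carbons, and C3a–C3. Both form in one flask from a 2-oxabicyclo[2.2.2]oct-5-en-4-ol whose ether carbon (future C3) links the C7 oxygen to the carbinol carbon (future C4) and bears C2=C1 as an E-alkene. An anionic oxy-Cope shift through an enforced boat carries C1 to C7a on the face of the C7 oxygen; acid then turns the cyclic enol ether into the C3 aldehyde, which closes ring D onto C3a by aldol condensation and frees the C7 hydroxyl. The step exploits the cis C7–O/C7a–C1 relationship and the oxygenated C4.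

Key step: step 11

Remark: locants C1–C7a are those of the 1H-indene core of the target (ring C six-membered, ring D five-membered); the two faces of the oxabicyclo[2.2.2]octene are named after its etheno (C5=C6) and ethano (C7–C8) bridges; the enol-ether geometry of 7 and the acetal configuration of 8, 9 and 10 are of no consequence and are carried as mixtures.

Step 1
Reactants: 1 4-methoxy-2-methylphenol
Product: 2 4,4-dimethoxy-2-methylcyclohexa-2,5-dien-1-one
Conditions: PhI(OAc)2, MeOH, 0 °C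
Reagents that add atoms: methanol, CO
Why: Oxidative dearomatisation of a para-alkoxyphenol by the trivalent iodine reagent in methanol traps the phenoxenium ion at the methoxy-bearing carbon and gives the quinone monoketal, with no stereocentre formed.

Step 2
Reactants: 2 4,4-dimethoxy-2-methylcyclohexa-2,5-dien-1-one
Product: 3 4,4-dimethoxy-2-methylcyclohex-2-en-1-one
Conditions: H2 (1 atm), RhCl(PPh3)3 (cat.), benzene, 25 °C
Reagents that add atoms: none
Why: Homogeneous hydrogenation with the monovalent rhodium complex is sensitive to alkene substitution, so the disubstituted C5=C6 bond should be saturated while the trisubstituted methyl-bearing enone and the ketal stay.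

Step 3
Reactants: 3 4,4-dimethoxy-2-methylcyclohex-2-en-1-one
Product: 5 (4R)-4-hydroxy-3-methylcyclohex-2-en-1-one, via allylic alcohol ketal 4 (not isolated)
Conditions: (S)-2-methyl-CBS-oxazaborolidine (cat.), BH3·SMe2, THF, −20 °C; then 1 M HCl, THF, 0 °C
Reagents that add atoms: water, O
Why: Corey–Bakshi–Shibata (CBS) reduction in which the alkenyl carbon acts as the large group, so that the S catalyst should give the R carbinol, followed by acid hydrolysis of the dimethyl ketal to the enone.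

Step 4
Reactants: 5 (4R)-4-hydroxy-3-methylcyclohex-2-en-1-one; 6 (methoxymethyl)triphenylphosphonium chloride
Product: 7 triethyl{[(1R)-4-(methoxymethylidene)-2-methylcyclohex-2-en-1-yl]oxy}silane (E/Z mixture)
Conditions: 6, KN(SiMe3)2, THF, −78 to 0 °C; then 5; then Et3SiCl, 0 °C
Reagents that add atoms: chlorotriethylsilane, CC[Si](Cl)(CC)CC
Why: Wittig methoxymethylenation of the enone carbonyl (the hydroxyl rides as its potassium alkoxide and is capped in the same flask) gives the 1-methoxy diene, whose geometry is irrelevant because this carbon becomes tetrahedral in the next step.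

Step 5
Reactants: 7 triethyl{[(1R)-4-(methoxymethylidene)-2-methylcyclohex-2-en-1-yl]oxy}silane
Product: 9 (1R,4R)-6-methyl-2-oxabicyclo[2.2.2]oct-5-ene-3,4-diol (bridged lactol), via spiro epoxy ether 8 (not isolated)
Conditions: dimethyldioxirane, acetone/CH2Cl2, −78 °C; then pyridinium p-toluenesulfonate, THF/H2O, 0 to 25 °C
Reagents that add atoms: dimethyldioxirane, CC1(C)OO1; water, O
Why: Rubottom-type epoxidation of the electron-rich enol-ether alkene should occur anti to the pseudo-axial silyloxy group (held axial by allylic strain with the ring methyl), which places the new tertiary oxygen trans to the ring oxygen substituent, and aqueous acid then opens the epoxy ether, removes the silyl group and lets the hydroxy aldehyde close to the bridged lactol that only this epimer can form.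

Step 6
Reactants: 9 (1R,4R)-6-methyl-2-oxabicyclo[2.2.2]oct-5-ene-3,4-diol
Product: 10 (1R,4R)-4-hydroxy-6-methyl-2-oxabicyclo[2.2.2]oct-5-en-3-yl acetate
Conditions: Ac2O, pyridine, CH2Cl2, 0 °C
Reagents that add atoms: acetic anhydride, CC(=O)OC(C)=O
Why: Chemoselective acetylation of the hemiacetal hydroxyl, the tertiary bridgehead hydroxyl being too hindered to react without an acyl-transfer catalyst.

Step 7
Reactants: 11 3-methylideneoxolan-2-one
Product: 12 (3R)-3-methyloxolan-2-one
Conditions: H2 (50 bar), Ru(OAc)2[(S)-BINAP] (cat.), CH2Cl2/MeOH, 50 °C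
Reagents that add atoms: none
Why: Asymmetric hydrogenation of the exocyclic alkene with the divalent ruthenium–BINAP catalyst sets the methyl stereocentre, the BINAP antipode being the one chosen to give the R lactone.

Step 8
Reactants: 12 (3R)-3-methyloxolan-2-one
Product: 14 (3R)-3-methylpent-4-yn-1-ol, via lactol 13 (not isolated)
Conditions: iBu2AlH, CH2Cl2, −78 °C; then MeOH, K2CO3, dimethyl (1-diazo-2-oxopropyl)phosphonate, 0 to 25 °C
Reagents that add atoms: dimethyl (1-diazo-2-oxopropyl)phosphonate, COP(=O)(OC)C(=[N+]=[N-])C(C)=O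
Why: Half-reduction to the lactol and Ohira–Bestmann homologation of its open hydroxy-aldehyde form give the terminal alkyne, the mild carbonate conditions being chosen to keep the adjacent stereocentre intact.

Step 9
Reactants: 14 (3R)-3-methylpent-4-yn-1-ol
Product: 15 tert-butyl{[(3R)-3-methylpent-4-yn-1-yl]oxy}diphenylsilane
Conditions: t-BuPh2SiCl, imidazole, DMF, 25 °C
Reagents that add atoms: tert-butyl(chloro)diphenylsilane, CC(C)(C)[Si](Cl)(c1ccccc1)c1ccccc1
Why: Silylation of the primary alcohol with a group that withstands aluminium reagents, potassium hydride and aqueous acid.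

Step 10
Reactants: 10 (1R,4R)-4-hydroxy-6-methyl-2-oxabicyclo[2.2.2]oct-5-en-3-yl acetate; 15 tert-butyl{[(3R)-3-methylpent-4-yn-1-yl]oxy}diphenylsilane
Product: 17 (1R,3R,4R)-3-{(1E,3R)-5-[(tert-butyldiphenylsilyl)oxy]-2,3-dimethylpent-1-en-1-yl}-6-methyl-2-oxabicyclo[2.2.2]oct-5-en-4-ol, via alkenylalane 16 (not isolated)
Conditions: 15, AlMe3, Cp2ZrCl2 (cat.), CH2Cl2, 0 to 25 °C; then 10, CH2Cl2, −30 to 0 °C
Reagents that add atoms: trimethylaluminium, C[Al](C)C
Why: Zirconium-catalysed syn-carboalumination (Negishi carboalumination) fixes the E trisubstituted alkene and brings in the methyl group, and the alkenylalane then ionises the anomeric acetate and adds to the bridged oxocarbenium ion from its less hindered face beside the etheno bridge (C-glycosylation-type acetal substitution), which sets C3 with the alkenyl group syn to C5=C6.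

Step 11
Reactants: 17 (1R,3R,4R)-3-{(1E,3R)-5-[(tert-butyldiphenylsilyl)oxy]-2,3-dimethylpent-1-en-1-yl}-6-methyl-2-oxabicyclo[2.2.2]oct-5-en-4-ol
Product: 20 (1S,7R,7aS)-1-{(2R)-4-[(tert-butyldiphenylsilyl)oxy]butan-2-yl}-7-hydroxy-1,7a-dimethyl-1,2,5,6,7,7a-hexahydro-4H-inden-4-one, via cis-fused chromenone enolate 18 (not isolated), via hydroxy keto aldehyde 19 (not isolated)
Conditions: KH, 18-crown-6, THF, 0 to 50 °C; then 2 M HCl, THF, 25 to 40 °C (same flask)
Reagents that add atoms: none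
Why: The potassium alkoxide of the bridgehead carbinol triggers an anionic oxy-Cope rearrangement of the 1,5-diene C6=C5–C4(O−)–C3–CH=C(alkenyl terminus) that joins C6 to the alkenyl terminus (C7a–C1 of the target) and breaks C3–C4, leaving a ketone enolate and a cyclic enol ether; acid then hydrolyses the enol ether to the C3 aldehyde, and the ketone enol at C3a adds to it and dehydrates (aldol condensation), forming C3a–C3. The closest known reaction type is the anionic oxy-Cope rearrangement of syn-alkenyl bicyclo[2.2.2]oct-5-en-2-olates to cis-fused bicyclic ketones, followed by intramolecular aldol condensation. The [3,3] shift closes the dihydropyran ring suprafacially on both allyl units through the boat that the bicycle enforces, and the aldol closes ring D in a 5-(enolexo)-exo-trig mode. C7a is set because the migrating carbon is tied to the C7 oxygen, so the new bond must form on that face; C1 is set by the E alkene geometry in the boat, where the methyl cis to C3 ends syn to C7 and the chain carbon ends syn to the C7a methyl, while C7 and the side-chain centre are carried through unchanged. The step needs the concerted shift to outrun alkoxide fragmentation and the aldol to use C3a and not C5: the tethered syn alkene secures the first, and the five-membered ring with irreversible dehydration to the conjugated enone secures the second (the C5 enol would need a seven-membered ring, and addition of the aldehyde enol to the ketone is reversible and cannot dehydrate). A silyl ether and not an ester is carried at the side-chain terminus because an ester there could acylate the enolate.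

Step 12
Reactants: 20 (1S,7R,7aS)-1-{(2R)-4-[(tert-butyldiphenylsilyl)oxy]butan-2-yl}-7-hydroxy-1,7a-dimethyl-1,2,5,6,7,7a-hexahydro-4H-inden-4-one
Product: 21 (1S,7R,7aS)-7-[(tert-butyldimethylsilyl)oxy]-1-{(2R)-4-[(tert-butyldiphenylsilyl)oxy]butan-2-yl}-1,7a-dimethyl-1,2,5,6,7,7a-hexahydro-4H-inden-4-one
Conditions: t-BuMe2SiOTf, 2,6-lutidine, CH2Cl2, −78 to 0 °C
Reagents that add atoms: tert-butyldimethylsilyl triflate, CC(C)(C)[Si](C)(C)OS(=O)(=O)C(F)(F)F
Why: Silylation of the hindered C7 hydroxyl with the reactive silyl triflate keeps this oxygen from O-alkylation and from capturing the ring A cation later.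

Step 13
Reactants: 22 2-methylprop-2-en-1-ol; 23 1-bromo-3-methylbut-2-ene
Product: 24 6-methyl-2-methylidenehept-5-en-1-ol
Conditions: n-BuLi (2 equiv), TMEDA, Et2O/hexane, 0 to 25 °C; then 23, −78 to 0 °C
Reagents that add atoms: none
Why: The O,C-dilithiated methallyl alcohol is alkylated at carbon by the allylic bromide (SN2 alkylation of an allylic dianion).

Step 14
Reactants: 24 6-methyl-2-methylidenehept-5-en-1-ol
Product: 25 4-[(2S)-3,3-dimethyloxiran-2-yl]-2-methylidenebutan-1-ol
Conditions: L-fructose-derived ketone (enantiomer of the D-fructose-derived Shi ketone, cat.), KHSO5 (as 2KHSO5·KHSO4·K2SO4), K2CO3, Bu4NHSO4, MeCN/CH2(OMe)2/aqueous buffer, 0 °C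
Reagents that add atoms: potassium peroxymonosulfate, [K+].[O-]S(=O)(=O)OO
Why: Shi epoxidation, in which the chiral dioxirane attacks the electron-rich trisubstituted alkene in preference to the 1,1-disubstituted one, the ketone antipode being the one chosen to give the S epoxide.

Step 15
Reactants: 25 4-[(2S)-3,3-dimethyloxiran-2-yl]-2-methylidenebutan-1-ol
Product: 27 (3S)-3-[3-(bromomethyl)but-3-en-1-yl]-2,2-dimethyloxirane, via allylic mesylate 26 (not isolated)
Conditions: MeSO2Cl, Et3N, CH2Cl2, −40 °C; then LiBr, THF, 0 °C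
Reagents that add atoms: lithium bromide, [Li+].[Br-]
Why: Mesylation and Finkelstein-type SN2 displacement by bromide give the allylic bromide without touching the trisubstituted epoxide.

Step 16
Reactants: 21 (1S,7R,7aS)-7-[(tert-butyldimethylsilyl)oxy]-1-{(2R)-4-[(tert-butyldiphenylsilyl)oxy]butan-2-yl}-1,7a-dimethyl-1,2,5,6,7,7a-hexahydro-4H-inden-4-one; 27 (3S)-3-[3-(bromomethyl)but-3-en-1-yl]-2,2-dimethyloxirane
Product: 28 (1S,7R,7aS)-7-[(tert-butyldimethylsilyl)oxy]-1-{(2R)-4-[(tert-butyldiphenylsilyl)oxy]butan-2-yl}-5-{4-[(2S)-3,3-dimethyloxiran-2-yl]-2-methylidenebutyl}-1,7a-dimethyl-1,2,5,6,7,7a-hexahydro-4H-inden-4-one (C5 epimers)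
Conditions: LiN(iPr)2, THF, −78 °C; then 27, DMPU, −78 to −20 °C
Reagents that add atoms: none
Why: Kinetic deprotonation of the cross-conjugated enone at the C5 methylene and SN2 alkylation by the allylic bromide; the new C5 centre is of no consequence because C5 becomes trigonal in the next step.

Step 17
Reactants: 28 (1S,7R,7aS)-7-[(tert-butyldimethylsilyl)oxy]-1-{(2R)-4-[(tert-butyldiphenylsilyl)oxy]butan-2-yl}-5-{4-[(2S)-3,3-dimethyloxiran-2-yl]-2-methylidenebutyl}-1,7a-dimethyl-1,2,5,6,7,7a-hexahydro-4H-inden-4-one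
Product: 29 (1S,7R,7aS)-7-[(tert-butyldimethylsilyl)oxy]-1-{(2R)-4-[(tert-butyldiphenylsilyl)oxy]butan-2-yl}-5-{4-[(2S)-3,3-dimethyloxiran-2-yl]-2-methylidenebutyl}-1,7a-dimethyl-2,6,7,7a-tetrahydro-1H-inden-4-yl trifluoromethanesulfonate
Conditions: KN(SiMe3)2, THF, −78 °C; then PhNTf2, −78 to 0 °C
Reagents that add atoms: N-phenylbis(trifluoromethanesulfonimide), O=S(=O)(N(c1ccccc1)S(=O)(=O)C(F)(F)F)C(F)(F)F
Why: Kinetic enolisation toward C5, which carries the only α-hydrogen and is deprotonated faster than the γ-position C2, and O-sulfonylation give the cross-conjugated dienyl triflate with the C4=C5 and C3=C3a double bonds of the target in place.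

Step 18
Reactants: 29 (1S,7R,7aS)-7-[(tert-butyldimethylsilyl)oxy]-1-{(2R)-4-[(tert-butyldiphenylsilyl)oxy]butan-2-yl}-5-{4-[(2S)-3,3-dimethyloxiran-2-yl]-2-methylidenebutyl}-1,7a-dimethyl-2,6,7,7a-tetrahydro-1H-inden-4-yl trifluoromethanesulfonate
Product: 30 (1S,7R,7aS)-7-[(tert-butyldimethylsilyl)oxy]-1-{(2R)-4-[(tert-butyldiphenylsilyl)oxy]butan-2-yl}-5-{[(1R,4S)-3,3-dimethyl-7-oxabicyclo[2.2.1]heptan-1-yl]methyl}-1,7a-dimethyl-2,6,7,7a-tetrahydro-1H-inden-4-yl trifluoromethanesulfonate
Conditions: BF3·OEt2, CH2Cl2, −78 °C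
Reagents that add atoms: none
Why: Lewis-acid epoxide–alkene cyclisation (cation–olefin type) in which the methylidene CH2 attacks the tertiary epoxide carbon in a 6-endo mode and the boron-bound alkoxide captures the resulting tertiary cation across the new ring to give the 7-oxabicyclo[2.2.1]heptane; the secondary C–O centre of the epoxide is untouched and dictates the bridgehead configuration.

Step 19
Reactants: 30 (1S,7R,7aS)-7-[(tert-butyldimethylsilyl)oxy]-1-{(2R)-4-[(tert-butyldiphenylsilyl)oxy]butan-2-yl}-5-{[(1R,4S)-3,3-dimethyl-7-oxabicyclo[2.2.1]heptan-1-yl]methyl}-1,7a-dimethyl-2,6,7,7a-tetrahydro-1H-inden-4-yl trifluoromethanesulfonate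
Product: 31 2-(trimethylsilyl)ethyl (1S,7R,7aS)-7-[(tert-butyldimethylsilyl)oxy]-1-{(2R)-4-[(tert-butyldiphenylsilyl)oxy]butan-2-yl}-5-{[(1S,4S)-3,3-dimethyl-7-oxabicyclo[2.2.1]heptan-1-yl]methyl}-1,7a-dimethyl-2,6,7,7a-tetrahydro-1H-indene-4-carboxylate
Conditions: Pd(OAc)2 (cat.), Fe(C5H4PPh2)2 (dppf), CO (1 atm), Me3SiCH2CH2OH, Et3N, DMF, 60 °C
Reagents that add atoms: carbon monoxide, [C-]#[O+]; 2-(trimethylsilyl)ethanol, C[Si](C)(C)CCO
Why: Palladium-catalysed alkoxycarbonylation of the alkenyl triflate (oxidative addition to zerovalent palladium, CO insertion, alcoholysis) installs the C4 carboxyl as a fluoride-labile ester.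

Step 20
Reactants: 31 2-(trimethylsilyl)ethyl (1S,7R,7aS)-7-[(tert-butyldimethylsilyl)oxy]-1-{(2R)-4-[(tert-butyldiphenylsilyl)oxy]butan-2-yl}-5-{[(1S,4S)-3,3-dimethyl-7-oxabicyclo[2.2.1]heptan-1-yl]methyl}-1,7a-dimethyl-2,6,7,7a-tetrahydro-1H-indene-4-carboxylate
Product: 32 (1S,7R,7aS)-5-{[(1S,4S)-3,3-dimethyl-7-oxabicyclo[2.2.1]heptan-1-yl]methyl}-7-hydroxy-1-[(2R)-4-hydroxybutan-2-yl]-1,7a-dimethyl-2,6,7,7a-tetrahydro-1H-indene-4-carboxylic acid
Conditions: Bu4NF, THF, 25 to 45 °C; aqueous NH4Cl work-up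
Reagents that add atoms: none
Why: Fluoride cleaves both silyl ethers and, by β-elimination, the 2-(trimethylsilyl)ethyl ester in one global deprotection.

Step 21
Reactants: 32 (1S,7R,7aS)-5-{[(1S,4S)-3,3-dimethyl-7-oxabicyclo[2.2.1]heptan-1-yl]methyl}-7-hydroxy-1-[(2R)-4-hydroxybutan-2-yl]-1,7a-dimethyl-2,6,7,7a-tetrahydro-1H-indene-4-carboxylic acid
Product: 33 (3R)-3-[(1S,7R,7aS)-4-carboxy-5-{[(1S,4S)-3,3-dimethyl-7-oxabicyclo[2.2.1]heptan-1-yl]methyl}-7-hydroxy-1,7a-dimethyl-2,6,7,7a-tetrahydro-1H-inden-1-yl]butanoic acid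
Conditions: TEMPO (cat.), PhI(OAc)2, MeCN/aqueous pH 7 buffer, 25 °C
Reagents that add atoms: water, O
Why: Oxoammonium (TEMPO) oxidation is selective for the primary alcohol and runs through the aldehyde hydrate to the acid, while the hindered secondary C7 hydroxyl should be left and a seven-membered lactol across the C7a–C1 bond is geometrically disfavoured.

Compound list
1 | 4-methoxy-2-methylphenol | COc1ccc(O)c(C)c1 | starting material
2 | 4,4-dimethoxy-2-methylcyclohexa-2,5-dien-1-one | COC1(OC)C=CC(=O)C(C)=C1 | intermediate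
3 | 4,4-dimethoxy-2-methylcyclohex-2-en-1-one | COC1(OC)CCC(=O)C(C)=C1 | intermediate
4 | (1R)-4,4-dimethoxy-2-methylcyclohex-2-en-1-ol | COC1(OC)CC[C@@H](O)C(C)=C1 | intermediate (not isolated)
5 | (4R)-4-hydroxy-3-methylcyclohex-2-en-1-one | O=C1CC[C@@H](O)C(C)=C1 | intermediate
6 | (methoxymethyl)triphenylphosphonium chloride | COC[P+](c1ccccc1)(c1ccccc1)c1ccccc1.[Cl-] | starting material
7 | triethyl{[(1R)-4-(methoxymethylidene)-2-methylcyclohex-2-en-1-yl]oxy}silane, E/Z mixture | COC=C1CC[C@@H](O[Si](CC)(CC)CC)C(C)=C1 | intermediate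
8 | triethyl{[(3R,6R)-2-methoxy-5-methyl-1-oxaspiro[2.5]oct-4-en-6-yl]oxy}silane, both C2 epimers | COC1O[C@@]12CC[C@@H](O[Si](CC)(CC)CC)C(C)=C2 | intermediate (not isolated)
9 | (1R,4R)-6-methyl-2-oxabicyclo[2.2.2]oct-5-ene-3,4-diol, both C3 epimers | O[C@@]12CC[C@@H](OC1O)C(C)=C2 | intermediate
10 | (1R,4R)-4-hydroxy-6-methyl-2-oxabicyclo[2.2.2]oct-5-en-3-yl acetate, both C3 epimers | O[C@@]12CC[C@@H](OC1OC(C)=O)C(C)=C2 | intermediate
11 | 3-methylideneoxolan-2-one | C=C1CCOC1=O | starting material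
12 | (3R)-3-methyloxolan-2-one | C[C@@H]1CCOC1=O | intermediate
13 | (3R)-3-methyloxolan-2-ol | C[C@@H]1CCOC1O | intermediate (not isolated)
14 | (3R)-3-methylpent-4-yn-1-ol | C#C[C@H](C)CCO | intermediate
15 | tert-butyl{[(3R)-3-methylpent-4-yn-1-yl]oxy}diphenylsilane | C#C[C@H](C)CCO[Si](c1ccccc1)(c1ccccc1)C(C)(C)C | intermediate
16 | {(1E,3R)-5-[(tert-butyldiphenylsilyl)oxy]-2,3-dimethylpent-1-en-1-yl}dimethylalumane | C[Al](C)/C=C(\C)[C@H](C)CCO[Si](c1ccccc1)(c1ccccc1)C(C)(C)C | intermediate (not isolated)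
17 | (1R,3R,4R)-3-{(1E,3R)-5-[(tert-butyldiphenylsilyl)oxy]-2,3-dimethylpent-1-en-1-yl}-6-methyl-2-oxabicyclo[2.2.2]oct-5-en-4-ol | O[C@@]12CC[C@@H](O[C@@H]1/C=C(\C)[C@H](C)CCO[Si](c1ccccc1)(c1ccccc1)C(C)(C)C)C(C)=C2 | intermediate
18 | (4R,4aR,8aR)-4-{(2R)-4-[(tert-butyldiphenylsilyl)oxy]butan-2-yl}-4,4a-dimethyl-4a,5,8,8a-tetrahydro-4H-chromen-6(7H)-one, cis-fused, present as its potassium enolate | O=C1CC[C@H]2OC=C[C@@](C)([C@H](C)CCO[Si](c3ccccc3)(c3ccccc3)C(C)(C)C)[C@@]2(C)C1 | intermediate (not isolated)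
19 | (3S,4R)-6-[(tert-butyldiphenylsilyl)oxy]-3-[(1R,2R)-2-hydroxy-1-methyl-5-oxocyclohexyl]-3,4-dimethylhexanal, in equilibrium with its six-membered lactol | O=CC[C@@](C)([C@H](C)CCO[Si](c1ccccc1)(c1ccccc1)C(C)(C)C)[C@@]1(C)CC(=O)CC[C@H]1O | intermediate (not isolated)
20 | (1S,7R,7aS)-1-{(2R)-4-[(tert-butyldiphenylsilyl)oxy]butan-2-yl}-7-hydroxy-1,7a-dimethyl-1,2,5,6,7,7a-hexahydro-4H-inden-4-one | C[C@H](CCO[Si](c1ccccc1)(c1ccccc1)C(C)(C)C)[C@]1(C)CC=C2C(=O)CC[C@@H](O)[C@]21C | intermediate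
21 | (1S,7R,7aS)-7-[(tert-butyldimethylsilyl)oxy]-1-{(2R)-4-[(tert-butyldiphenylsilyl)oxy]butan-2-yl}-1,7a-dimethyl-1,2,5,6,7,7a-hexahydro-4H-inden-4-one | C[C@H](CCO[Si](c1ccccc1)(c1ccccc1)C(C)(C)C)[C@]1(C)CC=C2C(=O)CC[C@@H](O[Si](C)(C)C(C)(C)C)[C@]21C | intermediate
22 | 2-methylprop-2-en-1-ol | CC(=C)CO | starting material
23 | 1-bromo-3-methylbut-2-ene | CC(C)=CCBr | starting material
24 | 6-methyl-2-methylidenehept-5-en-1-ol | OCC(=C)CCC=C(C)C | intermediate
25 | 4-[(2S)-3,3-dimethyloxiran-2-yl]-2-methylidenebutan-1-ol | OCC(=C)CC[C@@H]1OC1(C)C | intermediate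
26 | 4-[(2S)-3,3-dimethyloxiran-2-yl]-2-methylidenebutyl methanesulfonate | CS(=O)(=O)OCC(=C)CC[C@@H]1OC1(C)C | intermediate (not isolated)
27 | (3S)-3-[3-(bromomethyl)but-3-en-1-yl]-2,2-dimethyloxirane | BrCC(=C)CC[C@@H]1OC1(C)C | intermediate
28 | (1S,7R,7aS)-7-[(tert-butyldimethylsilyl)oxy]-1-{(2R)-4-[(tert-butyldiphenylsilyl)oxy]butan-2-yl}-5-{4-[(2S)-3,3-dimethyloxiran-2-yl]-2-methylidenebutyl}-1,7a-dimethyl-1,2,5,6,7,7a-hexahydro-4H-inden-4-one, C5 epimers | C[C@H](CCO[Si](c1ccccc1)(c1ccccc1)C(C)(C)C)[C@]1(C)CC=C2C(=O)C(CC(=C)CC[C@@H]3OC3(C)C)C[C@@H](O[Si](C)(C)C(C)(C)C)[C@]21C | intermediate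
29 | (1S,7R,7aS)-7-[(tert-butyldimethylsilyl)oxy]-1-{(2R)-4-[(tert-butyldiphenylsilyl)oxy]butan-2-yl}-5-{4-[(2S)-3,3-dimethyloxiran-2-yl]-2-methylidenebutyl}-1,7a-dimethyl-2,6,7,7a-tetrahydro-1H-inden-4-yl trifluoromethanesulfonate | C[C@H](CCO[Si](c1ccccc1)(c1ccccc1)C(C)(C)C)[C@]1(C)CC=C2C(OS(=O)(=O)C(F)(F)F)=C(CC(=C)CC[C@@H]3OC3(C)C)C[C@@H](O[Si](C)(C)C(C)(C)C)[C@]21C | intermediate
30 | (1S,7R,7aS)-7-[(tert-butyldimethylsilyl)oxy]-1-{(2R)-4-[(tert-butyldiphenylsilyl)oxy]butan-2-yl}-5-{[(1R,4S)-3,3-dimethyl-7-oxabicyclo[2.2.1]heptan-1-yl]methyl}-1,7a-dimethyl-2,6,7,7a-tetrahydro-1H-inden-4-yl trifluoromethanesulfonate | C[C@H](CCO[Si](c1ccccc1)(c1ccccc1)C(C)(C)C)[C@]1(C)CC=C2C(OS(=O)(=O)C(F)(F)F)=C(C[C@]34CC[C@H](O3)C(C)(C)C4)C[C@@H](O[Si](C)(C)C(C)(C)C)[C@]21C | intermediate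
31 | 2-(trimethylsilyl)ethyl (1S,7R,7aS)-7-[(tert-butyldimethylsilyl)oxy]-1-{(2R)-4-[(tert-butyldiphenylsilyl)oxy]butan-2-yl}-5-{[(1S,4S)-3,3-dimethyl-7-oxabicyclo[2.2.1]heptan-1-yl]methyl}-1,7a-dimethyl-2,6,7,7a-tetrahydro-1H-indene-4-carboxylate | C[C@H](CCO[Si](c1ccccc1)(c1ccccc1)C(C)(C)C)[C@]1(C)CC=C2C(C(=O)OCC[Si](C)(C)C)=C(C[C@]34CC[C@H](O3)C(C)(C)C4)C[C@@H](O[Si](C)(C)C(C)(C)C)[C@]21C | intermediate
32 | (1S,7R,7aS)-5-{[(1S,4S)-3,3-dimethyl-7-oxabicyclo[2.2.1]heptan-1-yl]methyl}-7-hydroxy-1-[(2R)-4-hydroxybutan-2-yl]-1,7a-dimethyl-2,6,7,7a-tetrahydro-1H-indene-4-carboxylic acid | C[C@H](CCO)[C@]1(C)CC=C2C(C(=O)O)=C(C[C@]34CC[C@H](O3)C(C)(C)C4)C[C@@H](O)[C@]21C | intermediate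
33 | (3R)-3-[(1S,7R,7aS)-4-carboxy-5-{[(1S,4S)-3,3-dimethyl-7-oxabicyclo[2.2.1]heptan-1-yl]methyl}-7-hydroxy-1,7a-dimethyl-2,6,7,7a-tetrahydro-1H-inden-1-yl]butanoic acid | C[C@H](CC(=O)O)[C@]1(C)CC=C2C(C(=O)O)=C(C[C@]34CC[C@H](O3)C(C)(C)C4)C[C@@H](O)[C@]21C | target

Total step count: 21. Longest linear sequence: 15 steps (steps 1–6, 10–12 and 16–21).

Steps most likely to fail

Step 11 (key step). The hindered [3,3] shift has to join two fully substituted carbons, and the potassium alkoxide may instead fragment heterolytically at the C3–C4 bond or undergo a [1,3] shift, so that material is lost before the new C7a–C1 bond forms. The fallback leaves the ionic manifold and runs the rearrangement as a neutral, strictly concerted siloxy-Cope reaction on a different substrate. Setting out from 17, silylation (Me3SiCl, imidazole, DMF) would give trimethyl{[(1R,3R,4R)-3-{(1E,3R)-5-[(tert-butyldiphenylsilyl)oxy]-2,3-dimethylpent-1-en-1-yl}-6-methyl-2-oxabicyclo[2.2.2]oct-5-en-4-yl]oxy}silane F1. Heating F1 in a sealed tube (o-dichlorobenzene, about 230 °C) should give, through the same enforced boat and without any alkoxide that could fragment, the silyl enol ether tert-butyl{(3R)-3-[(4R,4aR,8aR)-4,4a-dimethyl-6-[(trimethylsilyl)oxy]-4a,7,8,8a-tetrahydro-4H-chromen-4-yl]butoxy}diphenylsilane F2. Aqueous HCl in THF would then cleave both enol ethers and bring about the aldol condensation, which comes back to the route at 20.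

Step 10. Methyl instead of alkenyl may be transferred from aluminium, or the oxocarbenium ion next to the aluminium alkoxide may open or undergo a 1,2-shift before it is trapped. The fallback replaces the one-pot alane by an isolated boron nucleophile and an external Lewis acid. Setting out from 15, carboalumination as before and quenching with I2 would give tert-butyl{[(3R,4E)-5-iodo-3,4-dimethylpent-4-en-1-yl]oxy}diphenylsilane F3. Iodine–lithium exchange (t-BuLi, Et2O, −78 °C) would give {(1E,3R)-5-[(tert-butyldiphenylsilyl)oxy]-2,3-dimethylpent-1-en-1-yl}lithium F4, which is not isolated. Borylation with B(OiPr)3 and treatment with KHF2 would give potassium {(1E,3R)-5-[(tert-butyldiphenylsilyl)oxy]-2,3-dimethylpent-1-en-1-yl}trifluoroborate F5. F5 and acetate 10 with BF3·OEt2 in MeCN at −40 °C should then undergo the same face-selective substitution, now with no transferable methyl group present, and come back to the route at 17.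

Step 18. The tertiary cation may lose a proton, the epoxide may rearrange to a carbonyl compound, or another oxygen donor may capture the cation before the boron-bound alkoxide closes the ether bridge. The fallback separates ring formation from ether formation and makes the ring by a radical path. Setting out from 29, Cp2TiCl (trivalent titanium, made from Cp2TiCl2 and Mn in THF) should open the epoxide homolytically, cyclise 6-endo onto the methylidene group and end by β-hydride elimination to give (1S,7R,7aS)-7-[(tert-butyldimethylsilyl)oxy]-1-{(2R)-4-[(tert-butyldiphenylsilyl)oxy]butan-2-yl}-5-{[(4S)-4-hydroxy-5,5-dimethylcyclohex-1-en-1-yl]methyl}-1,7a-dimethyl-2,6,7,7a-tetrahydro-1H-inden-4-yl trifluoromethanesulfonate F6, together with its ring A double-bond isomers. Cobalt-catalysed Markovnikov hydroalkoxylation (Co(salen) with divalent cobalt, N-fluoro-2,4,6-trimethylpyridinium triflate, PhSiH3), in which the free hydroxyl adds across the ring to the tertiary carbon from every alkene isomer, should then come back to the route at 30.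

Further compounds
F1 | step 11 | trimethyl{[(1R,3R,4R)-3-{(1E,3R)-5-[(tert-butyldiphenylsilyl)oxy]-2,3-dimethylpent-1-en-1-yl}-6-methyl-2-oxabicyclo[2.2.2]oct-5-en-4-yl]oxy}silane | C[Si](C)(C)O[C@@]12CC[C@@H](O[C@@H]1/C=C(\C)[C@H](C)CCO[Si](c1ccccc1)(c1ccccc1)C(C)(C)C)C(C)=C2
F2 | step 11 | tert-butyl{(3R)-3-[(4R,4aR,8aR)-4,4a-dimethyl-6-[(trimethylsilyl)oxy]-4a,7,8,8a-tetrahydro-4H-chromen-4-yl]butoxy}diphenylsilane | C[Si](C)(C)OC1=C[C@@]2(C)[C@@H](CC1)OC=C[C@@]2(C)[C@H](C)CCO[Si](c1ccccc1)(c1ccccc1)C(C)(C)C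
F3 | step 10 | tert-butyl{[(3R,4E)-5-iodo-3,4-dimethylpent-4-en-1-yl]oxy}diphenylsilane | I/C=C(\C)[C@H](C)CCO[Si](c1ccccc1)(c1ccccc1)C(C)(C)C
F4 | step 10 | {(1E,3R)-5-[(tert-butyldiphenylsilyl)oxy]-2,3-dimethylpent-1-en-1-yl}lithium | [Li]/C=C(\C)[C@H](C)CCO[Si](c1ccccc1)(c1ccccc1)C(C)(C)C
F5 | step 10 | potassium {(1E,3R)-5-[(tert-butyldiphenylsilyl)oxy]-2,3-dimethylpent-1-en-1-yl}trifluoroborate | [K+].F[B-](F)(F)/C=C(\C)[C@H](C)CCO[Si](c1ccccc1)(c1ccccc1)C(C)(C)C
F6 | step 18 | (1S,7R,7aS)-7-[(tert-butyldimethylsilyl)oxy]-1-{(2R)-4-[(tert-butyldiphenylsilyl)oxy]butan-2-yl}-5-{[(4S)-4-hydroxy-5,5-dimethylcyclohex-1-en-1-yl]methyl}-1,7a-dimethyl-2,6,7,7a-tetrahydro-1H-inden-4-yl trifluoromethanesulfonate | C[C@H](CCO[Si](c1ccccc1)(c1ccccc1)C(C)(C)C)[C@]1(C)CC=C2C(OS(=O)(=O)C(F)(F)F)=C(CC3=CC[C@H](O)C(C)(C)C3)C[C@@H](O[Si](C)(C)C(C)(C)C)[C@]21C
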